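The ratio of first nucleophile to substrate charged is 1.30 in the amber run and 0.650 in the red run, where first nucleophile is therefore the limiting reagent if each target takes one.

| flask | substrate | first nucleophile | second nucleophile | remark | time |
|---|---|---|---|---|---|
| amber | 0.20 M | 0.26 M | 0.27 M | run made earlier |  |
| red | 0.40 M | 0.26 M | 0.18 M | run made earlier |  |
| alder | 0.20 M | 0.260 M | 0.180 M |  | 20 h |
| larch | 0.20 M | 0.650 M | 0.180 M |  | 20 h |
| ash | 0.20 M | 1.60 M | 0.180 M |  | 20 h |

| run | time / h | target / % | other capture product / % | intermediate / % | substrate / % |
|---|---|---|---|---|---|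
| amber | 0.667 | 2.2 | 0.1 | 0.8 | 96.6 |
| amber | 1.33 | 4.8 | 0.6 | 0 | 94.8 |
| amber | 2.00 | 6.8 | 1.0 | 0.5 | 92.1 |
| amber | 2.50 | 8.9 | 1.1 | 0.2 | 89.3 |
| amber | 3.00 | 11.4 | 0.7 | 0 | 89.2 |
| amber | 4.00 | 13.7 | 1.1 | 0.7 | 85.5 |
| red | 0.250 | 0.8 | 0.1 | 0.1 | 98.5 |
| red | 0.833 | 3.0 | 0.7 | 0.6 | 96.2 |
| red | 1.33 | 4.5 | 0.2 | 1.3 | 95.0 |
| red | 2.00 | 6.4 | 0.6 | 0 | 93.1 |
| red | 3.00 | 10.2 | 0.2 | 0 | 89.8 |
| red | 4.00 | 12.7 | 0.4 | 0.5 | 86.1 |

(scatter of a reading: 0.5 percentage points)



- which of these there is most of at the end, counted by the substrate in it, alder (substrate / other capture product / target / intermediate)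
- which of these there is most of at the end, counted by the substrate in it, larch (substrate / other capture product / target / intermediate)
- which of these there is most of at the end, counted by the substrate in it, ash (substrate / other capture product / target / intermediate)
- how much there is at the end of the one of these that leads, in percent of the substrate charged: alder
- how much there is at the end of the one of these that leads, in percent of the substrate charged: larch
- how much there is at the end of the one of these that leads, in percent of the substrate charged: ash

Yet the logarithm of the substrate's fall gives 0.0392 h⁻¹ in amber and 0.0374 h⁻¹ in red, as if the ratio did not matter. It clears up when I count what has been spent. If each substrate lost takes one first nucleophile, the readings at 4.00 h leave 88.8% of amber's first nucleophile and 78.6% of red's, and the last substrate readings differ by 0.6 percentage points against a scatter of 0.5 points.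

So I try a rate proportional to both. Let a and b be the fractions of substrate and first nucleophile left, and r the ratio. Then the loss of a is k·a·b, with b = one − (one − a)/r, which integrates to ln(b/a) = k(one − one/r)t. I call k the opening loss rate, the share of substrate lost per hour at the start. Amber's last reading gives 0.0416 h⁻¹ and red's 0.0422 h⁻¹, so I carry 0.0419 h⁻¹.

Both runs hold the same first nucleophile charge, so scaling k with that charge is my untested assumption. It gives 0.105 h⁻¹ for larch and 0.258 h⁻¹ for ash. Solving for a at 20 h, and reading the rest as target, I reckon alder at 52.0% substrate, which leads. For larch I reckon 17.5% substrate, so 82.5% target, and for ash 0.961% substrate, so 99.0% target.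

The forecast, which differs from me on alder's leader and on the larch and ash amounts, puts target first in each flask at 49.5%, 51.5% and 52.5%, saying of first nucleophile's effect on the rate “I assume none”.

The flasks give substrate leading alder at 52.6%, and target leading larch at 73.4% and ash at 89.5%.

    2 second nucleophile → self-condensation product B (k = 0.230 M⁻¹ h⁻¹)
    second nucleophile → decomposed reagent (k = 0.180 h⁻¹)
    substrate ⇌ intermediate (K = 0.00570, k = 0.200 h⁻¹)
    second nucleophile + intermediate → other capture product (k = 2.80 M⁻¹ h⁻¹)
    first nucleophile + intermediate → target (k = 32.0 M⁻¹ h⁻¹)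
    2 substrate → self-condensation product A (k = 2.10 × 10⁻⁴ M⁻¹ h⁻¹)

In ash at 5.08 h, intermediate falls back 0.72 times as fast as it goes on. The forward step from substrate has a half-life of 3.5 h by itself, the way back not counted. Ash's end amounts put its opening loss rate at 0.125 h⁻¹, below my scaled 0.258 h⁻¹. With that rate the closed form gives 24.5% for ash read at 12 h, where the flask holds 24.9% substrate.

The numbers in the tables are calculated with constants of no real substance.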